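## Retrosynthetic overview

1. Target ⇐ diol tropone: the last step oxidises the 3-hydroxypropyl chain to the acid; both silyl ethers fall off in the tropone-forming acid step.
2. Tropone ring (formed last) ⇐ C3a=C4 by intramolecular vinylogous aldol condensation and C5=C6 by Knoevenagel condensation: spiro 2-alkylidenetetrahydrofuran β-keto ester + 1,1-dimethoxypropan-2-one.
3. Oxygen five-membered ring (formed second) ⇐ spiro γ-lactone + dianion of methyl 3-oxopentanoate; lactone ⇐ SmI2 ketyl–acrylate coupling on the cyclohexanone, which sets the spiro centre.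
4. Cyclohexanone ⇐ (S)-carvone: two enolate alkylations at C6 (quaternary centre), hydration of the isopropenyl group, face-selective enone hydrogenation (C2 methyl centre).
5. Ring order: cyclohexane (chiral pool) → spiro lactone, then dihydrofuran → seven-membered tropone.

Assumption: tert-butyl(3-iodopropoxy)dimethylsilane, methyl 3-oxopentanoate, 1,1-dimethoxypropan-2-one and SmI2 (0.1 M in THF) are taken as commercial. The route is designed on paper and has not been run; the tropone annulation (steps 8 and 9) has no close precedent.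

## Route

Step 1
Reactants: 1 (S)-(+)-carvone
Product: 3 (5S)-2,6-dimethyl-5-(prop-1-en-2-yl)cyclohex-2-en-1-one (C6 epimer mixture), via lithium dienolate 2 (not isolated)
Conditions: LiN(i-Pr)2, THF, −78 °C; MeI, −78 to 0 °C
Reagents that add atoms: iodomethane (CI)
Why: Kinetic deprotonation at the alpha-prime carbon gives the cross-conjugated dienolate, which is C-methylated (enolate alkylation); the new C6 centre is a mixture that is erased in step 2.

Step 2
Reactants: 3 (5S)-2,6-dimethyl-5-(prop-1-en-2-yl)cyclohex-2-en-1-one; 4 tert-butyl(3-iodopropoxy)dimethylsilane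
Product: 6 (5R,6R)-6-[3-(tert-butyldimethylsilyloxy)propyl]-2,6-dimethyl-5-(prop-1-en-2-yl)cyclohex-2-en-1-one, via lithium enolate 5 (not isolated)
Conditions: LiN(i-Pr)2, THF, −78 °C; DMPU; 4, −78 °C to rt
Reagents that add atoms: none
Why: Enolate alkylation (SN2) in which the primary iodide attacks the planar C6 enolate anti to the neighbouring isopropenyl group, so the quaternary centre forms with the chain trans and the methyl cis to isopropenyl (6R).

Step 3
Reactants: 6 (5R,6R)-6-[3-(tert-butyldimethylsilyloxy)propyl]-2,6-dimethyl-5-(prop-1-en-2-yl)cyclohex-2-en-1-one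
Product: 8 (5S,6R)-6-[3-(tert-butyldimethylsilyloxy)propyl]-5-(2-hydroxypropan-2-yl)-2,6-dimethylcyclohex-2-en-1-one, via organomercurial 7 (not isolated)
Conditions: Hg(OAc)2, THF/H2O, rt; then NaBH4, 3 M aq NaOH, 0 °C
Reagents that add atoms: water (O)
Why: Markovnikov oxymercuration–demercuration hydrates the electron-rich 1,1-disubstituted alkene while the electron-poor enone C=C is inert to the mercury electrophile; no ring stereocentre is touched.

Step 4
Reactants: 8 (5S,6R)-6-[3-(tert-butyldimethylsilyloxy)propyl]-5-(2-hydroxypropan-2-yl)-2,6-dimethylcyclohex-2-en-1-one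
Product: 9 (5S,6R)-6-[3-(tert-butyldimethylsilyloxy)propyl]-2,6-dimethyl-5-[2-(triethylsilyloxy)propan-2-yl]cyclohex-2-en-1-one
Conditions: Et3SiOTf, 2,6-lutidine, CH2Cl2, −78 to 0 °C
Reagents that add atoms: triethylsilyl trifluoromethanesulfonate (CC[Si](CC)(CC)OS(=O)(=O)C(F)(F)F)
Why: Silyl triflate silylation of the hindered tertiary alcohol; the very bulky C5 group now stays equatorial and locks the ring with the C6 methyl axial, which controls steps 5 and 6.

Step 5
Reactants: 9 (5S,6R)-6-[3-(tert-butyldimethylsilyloxy)propyl]-2,6-dimethyl-5-[2-(triethylsilyloxy)propan-2-yl]cyclohex-2-en-1-one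
Product: 10 (2R,5S,6R)-6-[3-(tert-butyldimethylsilyloxy)propyl]-2,6-dimethyl-5-[2-(triethylsilyloxy)propan-2-yl]cyclohexan-1-one
Conditions: H2 (1 atm), Pd/C, EtOAc, rt
Reagents that add atoms: none
Why: Heterogeneous syn-hydrogenation of the enone C=C on the face opposite the axial C6 methyl delivers H to C2 from the side of the propyl chain, so the C2 methyl ends cis to the C6 methyl and to the C5 group (2R, kinetic epimer).

Step 6
Reactants: 10 (2R,5S,6R)-6-[3-(tert-butyldimethylsilyloxy)propyl]-2,6-dimethyl-5-[2-(triethylsilyloxy)propan-2-yl]cyclohexan-1-one; 11 methyl acrylate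
Product: 13 (5R,6R,7S,10R)-6-[3-(tert-butyldimethylsilyloxy)propyl]-6,10-dimethyl-7-[2-(triethylsilyloxy)propan-2-yl]-1-oxaspiro[4.5]decan-2-one, via hydroxy ester 12 (not isolated)
Conditions: SmI2, t-BuOH, THF, −78 °C to rt
Reagents that add atoms: none
Why: SmI2 ketyl–olefin reductive coupling followed by spontaneous lactonisation; the ketyl carbon bonds to the acrylate axially on the face free of the two axial methyl groups, so the new C–C bond is trans and the C–O bond cis to both methyls (spiro centre 5R) under non-basic conditions that do not epimerise C10.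

Step 7
Reactants: 13 (5R,6R,7S,10R)-6-[3-(tert-butyldimethylsilyloxy)propyl]-6,10-dimethyl-7-[2-(triethylsilyloxy)propan-2-yl]-1-oxaspiro[4.5]decan-2-one; 14 methyl 3-oxopentanoate
Product: 17 methyl 4-[(5R,6R,7S,10R)-6-[3-(tert-butyldimethylsilyloxy)propyl]-6,10-dimethyl-7-[2-(triethylsilyloxy)propan-2-yl]-1-oxaspiro[4.5]decan-2-ylidene]-3-oxopentanoate (E/Z mixture), via dilithium dianion 15 (not isolated), via hemiketal 16 (not isolated)
Conditions: 14 (3 equiv), LiN(i-Pr)2 (6 equiv), THF, 0 °C; 13, −78 to 0 °C; AcOH; then PPTS (cat.), CH2Cl2, rt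
Reagents that add atoms: none
Why: Claisen-type acylation of the gamma-carbon of the β-keto ester dianion by the lactone carbonyl, then acid-catalysed dehydration of the cyclic hemiketal to the push–pull 2-alkylidenetetrahydrofuran; the C–O bond at the spiro centre is never broken, so its configuration is kept.

Step 8
Reactants: 17 methyl 4-[(5R,6R,7S,10R)-spiro-2-ylidene]-3-oxopentanoate (as above); 18 1,1-dimethoxypropan-2-one
Product: 19 methyl 2-(1,1-dimethoxypropan-2-ylidene)-3-oxo-4-[(5R,6R,7S,10R)-6-[3-(tert-butyldimethylsilyloxy)propyl]-6,10-dimethyl-7-[2-(triethylsilyloxy)propan-2-yl]-1-oxaspiro[4.5]decan-2-ylidene]pentanoate (alkene isomer mixture)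
Conditions: TiCl4, pyridine, THF, 0 °C to rt
Reagents that add atoms: none
Why: Lehnert-type Knoevenagel condensation of the β-keto ester methylene with the activated ketone of the keto acetal (the aldehyde carbon stays masked, which fixes the methyl next to the ester carbon); no stereocentre forms and the alkene geometry equilibrates in step 9.

Step 9
Reactants: 19 methyl 2-(1,1-dimethoxypropan-2-ylidene)-3-oxo-4-[(5R,6R,7S,10R)-spiro-2-ylidene]pentanoate (as above)
Product: 22 methyl (2R,2'R,3'S,6'R)-3'-(2-hydroxypropan-2-yl)-2'-(3-hydroxypropyl)-2',5,6',8-tetramethyl-7-oxo-3,7-dihydrospiro[cyclohepta[b]furan-2,1'-cyclohexane]-6-carboxylate, via enal 20 (not isolated), via bis-silyl tropone 21 (not isolated)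
Conditions: 1 M aq HCl, THF, 40 °C
Reagents that add atoms: none
Why: Acetal hydrolysis unmasks an enal that undergoes intramolecular vinylogous aldol condensation with the gamma-methylene of the vinylogous ester (seven-membered ring closure driven by formation of the aromatic tropone), and the same dilute acid removes both silyl ethers; no stereocentre is touched.

Step 10
Reactants: 22 methyl (2R,2'R,3'S,6'R)-3'-(2-hydroxypropan-2-yl)-2'-(3-hydroxypropyl)-2',5,6',8-tetramethyl-7-oxo-3,7-dihydrospiro[cyclohepta[b]furan-2,1'-cyclohexane]-6-carboxylate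
Product: 24 3-[(2R,2'R,3'S,6'R)-3'-(2-hydroxypropan-2-yl)-6-(methoxycarbonyl)-2',5,6',8-tetramethyl-7-oxo-3,7-dihydrospiro[cyclohepta[b]furan-2,1'-cyclohexan]-2'-yl]propanoic acid (CNP0448476.2), via aldehyde 23 (not isolated)
Conditions: TEMPO (cat.), PhI(OAc)2, MeCN/H2O (1:1), rt
Reagents that add atoms: water (O)
Why: Oxoammonium (TEMPO/PhI(OAc)2) oxidation takes the primary alcohol through the aldehyde hydrate to the carboxylic acid and leaves the tertiary alcohol, the methyl ester and the tropone untouched.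

## Compound list

1 | (S)-(+)-carvone, (5S)-2-methyl-5-(prop-1-en-2-yl)cyclohex-2-en-1-one | O=C1C(C)=CC[C@H](C(C)=C)C1 | starting material
2 | lithium dienolate of 1 (C6-deprotonated, cross-conjugated) | [Li+].[O-]C1=C[C@@H](C(C)=C)CC=C1C | intermediate
3 | (5S)-2,6-dimethyl-5-(prop-1-en-2-yl)cyclohex-2-en-1-one, C6 epimer mixture | O=C1C(C)=CC[C@H](C(C)=C)C1C | intermediate
4 | tert-butyl(3-iodopropoxy)dimethylsilane | CC(C)(C)[Si](C)(C)OCCCI | starting material
5 | lithium enolate of 3 (C1–C6 enolate) | [Li+].[O-]C1=C(C)[C@@H](C(C)=C)CC=C1C | intermediate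
6 | (5R,6R)-6-[3-(tert-butyldimethylsilyloxy)propyl]-2,6-dimethyl-5-(prop-1-en-2-yl)cyclohex-2-en-1-one (chain trans to isopropenyl) | O=C1C(C)=CC[C@H](C(C)=C)[C@@]1(C)CCCO[Si](C)(C)C(C)(C)C | intermediate
7 | organomercurial: 6 with the isopropenyl group turned into C(CH3)(OH)CH2HgOAc (carbinol carbon as a mixture) | O=C1C(C)=CC[C@H](C(C)(O)C[Hg]OC(C)=O)[C@@]1(C)CCCO[Si](C)(C)C(C)(C)C | intermediate
8 | (5S,6R)-6-[3-(tert-butyldimethylsilyloxy)propyl]-5-(2-hydroxypropan-2-yl)-2,6-dimethylcyclohex-2-en-1-one | O=C1C(C)=CC[C@H](C(C)(C)O)[C@@]1(C)CCCO[Si](C)(C)C(C)(C)C | intermediate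
9 | (5S,6R)-6-[3-(tert-butyldimethylsilyloxy)propyl]-2,6-dimethyl-5-[2-(triethylsilyloxy)propan-2-yl]cyclohex-2-en-1-one | O=C1C(C)=CC[C@H](C(C)(C)O[Si](CC)(CC)CC)[C@@]1(C)CCCO[Si](C)(C)C(C)(C)C | intermediate
10 | (2R,5S,6R)-6-[3-(tert-butyldimethylsilyloxy)propyl]-2,6-dimethyl-5-[2-(triethylsilyloxy)propan-2-yl]cyclohexan-1-one (both methyls and the C5 group cis) | O=C1[C@H](C)CC[C@H](C(C)(C)O[Si](CC)(CC)CC)[C@@]1(C)CCCO[Si](C)(C)C(C)(C)C | intermediate
11 | methyl acrylate | C=CC(=O)OC | starting material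
12 | open-chain γ-hydroxy ester from ketyl addition (samarium alkoxide in the flask, drawn neutral) | O[C@]1(CCC(=O)OC)[C@H](C)CC[C@H](C(C)(C)O[Si](CC)(CC)CC)[C@@]1(C)CCCO[Si](C)(C)C(C)(C)C | intermediate
13 | (5R,6R,7S,10R)-6-[3-(tert-butyldimethylsilyloxy)propyl]-6,10-dimethyl-7-[2-(triethylsilyloxy)propan-2-yl]-1-oxaspiro[4.5]decan-2-one | O=C1O[C@]2(CC1)[C@H](C)CC[C@H](C(C)(C)O[Si](CC)(CC)CC)[C@@]2(C)CCCO[Si](C)(C)C(C)(C)C | intermediate
14 | methyl 3-oxopentanoate | CCC(=O)CC(=O)OC | starting material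
15 | dilithium dianion of 14 (C2 and C4 deprotonated) | [Li+].[Li+].C[CH-]C(=O)[CH-]C(=O)OC | intermediate
16 | cyclic hemiketal from addition of 15 to the lactone carbonyl of 13 (new centres as mixtures) | COC(=O)CC(=O)C(C)C1(O)O[C@]2(CC1)[C@H](C)CC[C@H](C(C)(C)O[Si](CC)(CC)CC)[C@@]2(C)CCCO[Si](C)(C)C(C)(C)C | intermediate
17 | methyl 4-[(5R,6R,7S,10R)-6-[3-(tert-butyldimethylsilyloxy)propyl]-6,10-dimethyl-7-[2-(triethylsilyloxy)propan-2-yl]-1-oxaspiro[4.5]decan-2-ylidene]-3-oxopentanoate, E/Z mixture | COC(=O)CC(=O)C(C)=C1O[C@]2(CC1)[C@H](C)CC[C@H](C(C)(C)O[Si](CC)(CC)CC)[C@@]2(C)CCCO[Si](C)(C)C(C)(C)C | intermediate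
18 | 1,1-dimethoxypropan-2-one | CC(=O)C(OC)OC | starting material
19 | methyl 2-(1,1-dimethoxypropan-2-ylidene)-3-oxo-4-[(5R,6R,7S,10R)-spiro-2-ylidene]pentanoate (Knoevenagel product of 17), alkene isomer mixture | COC(=O)C(=C(C)C(OC)OC)C(=O)C(C)=C1O[C@]2(CC1)[C@H](C)CC[C@H](C(C)(C)O[Si](CC)(CC)CC)[C@@]2(C)CCCO[Si](C)(C)C(C)(C)C | intermediate
20 | enal from acetal hydrolysis of 19 | COC(=O)C(=C(C)C=O)C(=O)C(C)=C1O[C@]2(CC1)[C@H](C)CC[C@H](C(C)(C)O[Si](CC)(CC)CC)[C@@]2(C)CCCO[Si](C)(C)C(C)(C)C | intermediate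
21 | bis-silyl ether of tropone 22 (triethylsilyl on the tertiary oxygen, tert-butyldimethylsilyl on the primary oxygen) | COC(=O)c1c(C)cc2c(c(C)c1=O)O[C@]1(C2)[C@H](C)CC[C@H](C(C)(C)O[Si](CC)(CC)CC)[C@@]1(C)CCCO[Si](C)(C)C(C)(C)C | intermediate
22 | methyl (2R,2'R,3'S,6'R)-3'-(2-hydroxypropan-2-yl)-2'-(3-hydroxypropyl)-2',5,6',8-tetramethyl-7-oxo-3,7-dihydrospiro[cyclohepta[b]furan-2,1'-cyclohexane]-6-carboxylate | COC(=O)c1c(C)cc2c(c(C)c1=O)O[C@]1(C2)[C@H](C)CC[C@H](C(C)(C)O)[C@@]1(C)CCCO | intermediate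
23 | aldehyde of 22 (3-oxopropyl chain) | COC(=O)c1c(C)cc2c(c(C)c1=O)O[C@]1(C2)[C@H](C)CC[C@H](C(C)(C)O)[C@@]1(C)CCC=O | intermediate
24 | 3-[(2R,2'R,3'S,6'R)-3'-(2-hydroxypropan-2-yl)-6-(methoxycarbonyl)-2',5,6',8-tetramethyl-7-oxo-3,7-dihydrospiro[cyclohepta[b]furan-2,1'-cyclohexan]-2'-yl]propanoic acid (CNP0448476.2) | COC(=O)c1c(C)cc2c(c(C)c1=O)O[C@]1(C2)[C@H](C)CC[C@H](C(C)(C)O)[C@@]1(C)CCC(=O)O | target

## Step count and risks

Total step count: 10. Longest linear sequence: 10 steps (1 to 24).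

Steps most likely to fail:

Step 5 (C2 methyl centre). The wanted ketone is the less stable epimer (two syn-axial methyl groups), and palladium can scramble it through enol forms. The fallback replaces hydrogen delivery from the catalyst by hydride conjugate addition and kinetic protonation. It sets out from 9: LiBH(s-Bu)3 in THF at −78 °C adds hydride to C3 and gives the lithium enolate F1. Quenching at −78 °C with AcOH protonates C2 on the face opposite the axial C6 methyl, and the sequence comes back to the route at 10.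

Step 8 (Knoevenagel condensation with a ketone at a hindered methylene). The fallback builds the same carbon–carbon double bond in another order and sets out from 17. Condensation with 2,2-dimethoxyacetaldehyde (piperidine, AcOH, benzene, reflux; an aldehyde condenses far more easily) gives the alkylidene keto ester F2. Conjugate addition of Me2CuLi (THF, −78 °C) brings in the missing ring methyl group and gives the keto ester acetal F3. The acid treatment of step 9 then closes the ring and removes both silyl groups to give the dihydrotropone diol F4. Dehydrogenation with DDQ (dioxane, rt) comes back to the route at 22.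

Step 9 (seven-membered aldol ring closure). The fallback makes the gamma-carbon an explicit nucleophile and the acetal an explicit electrophile, and sets out from 19. Soft enolisation with t-BuMe2SiOTf/Et3N (CH2Cl2, −78 °C) gives the silyl dienol ether F5. BF3·OEt2 (CH2Cl2, −78 °C) ionises the acetal and triggers an intramolecular vinylogous Mukaiyama addition that gives the methoxy cycloheptadienone F6. DBU eliminates methanol and the sequence comes back to the route at 21, which is desilylated to 22 with dilute aqueous acid as in step 9.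

## Further compounds

F1 | step 5 | lithium enolate (C1–C2) from conjugate reduction of 9 | [Li+].[O-]C1=C(C)CC[C@H](C(C)(C)O[Si](CC)(CC)CC)[C@@]1(C)CCCO[Si](C)(C)C(C)(C)C
F2 | step 8 | methyl 2-(2,2-dimethoxyethylidene)-3-oxo-4-[(5R,6R,7S,10R)-spiro-2-ylidene]pentanoate (alkylidene keto ester) | COC(=O)C(=CC(OC)OC)C(=O)C(C)=C1O[C@]2(CC1)[C@H](C)CC[C@H](C(C)(C)O[Si](CC)(CC)CC)[C@@]2(C)CCCO[Si](C)(C)C(C)(C)C
F3 | step 8 | methyl 2-(1,1-dimethoxypropan-2-yl)-3-oxo-4-[(5R,6R,7S,10R)-spiro-2-ylidene]pentanoate (keto ester acetal, new centres as mixtures) | COC(=O)C(C(C)C(OC)OC)C(=O)C(C)=C1O[C@]2(CC1)[C@H](C)CC[C@H](C(C)(C)O[Si](CC)(CC)CC)[C@@]2(C)CCCO[Si](C)(C)C(C)(C)C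
F4 | step 8 | 5,6-dihydro form of 22 (dihydrotropone diol, H on C5 and C6 of the seven-membered ring) | COC(=O)C1C(C)C=C2C(=C(C)C1=O)O[C@]1(C2)[C@H](C)CC[C@H](C(C)(C)O)[C@@]1(C)CCCO
F5 | step 9 | silyl dienol ether of 19 (tert-butyldimethylsilyl enol ether at the ketone, endocyclic 4,5-dihydrofuran double bond) | COC(=O)C(=C(C)C(OC)OC)C(O[Si](C)(C)C(C)(C)C)=C(C)C1=CC[C@@]2(O1)[C@H](C)CC[C@H](C(C)(C)O[Si](CC)(CC)CC)[C@@]2(C)CCCO[Si](C)(C)C(C)(C)C
F6 | step 9 | 4-methoxy-3a,4-dihydro form of 21 (methoxy cycloheptadienone, new centres as mixtures) | COC(=O)C1=C(C)C(OC)C2C(=C(C)C1=O)O[C@]1(C2)[C@H](C)CC[C@H](C(C)(C)O[Si](CC)(CC)CC)[C@@]1(C)CCCO[Si](C)(C)C(C)(C)C
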